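Which of Q, E and D leads at the end of theta and of eta, and how much of it stands there?

| flask | E | L | G | remark | time |
|---|---|---|---|---|---|
| Monday's | 0.050 M | 10 mol% | 11 mM | run made earlier |  |
| Tuesday's | 0.050 M | 10 mol% | 15 mM | run made earlier |  |
| theta | 0.050 M | 10 mol% | 20 mM |  | 2.5 h |
| eta | 0.050 M | 10 mol% | 24 mM |  | 2.5 h |

- Monday's (time / min: Q / %, D / %, E / %): 20.0: 27.0, 1.1, 72.0; 40.0: 36.0, 1.3, 63.5; 50.0: 38.0, 1.2, 60.7; 80.0: 41.4, 1.5, 57.3; 120: 43.1, 0.9, 56.5
- Tuesday's (time / min: Q / %, D / %, E / %): 8.00: 15.0, 1.2, 84.1; 20.0: 25.0, 0.6, 74.4; 40.0: 33.6, 0.2, 65.0; 60.0: 38.3, 1.2, 60.8; 80.0: 41.0, 0.8, 58.4; 120: 42.8, 0.9, 56.9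

(standard deviation of a reading: 0.3 percentage points)

1. which of these there is most of at the end, counted by the E in it, theta (Q / E / D)
2. which of these there is most of at the end, counted by the E in it, eta (Q / E / D)
3. how much there is at the end of the one of these that leads, in percent of the E charged: theta
4. how much there is at the end of the one of these that leads, in percent of the E charged: eta

- the earlier runs were read with a standard deviation of 0.3 percentage points

Both earlier runs flatten with E ahead of Q and D near 0.9%. We therefore read the end of Monday's run as a balance between E and Q, that is, as thermodynamic control. We carry one number, the plateau share: the part of E and Q together that stands as E once the two stop moving, read from Monday's last row as 56.7%.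

The objection is that a dying catalyst can also stop a run. Tuesday's run, with less Q than Monday's at 20.0 min, should then stop with clearly more E, yet its last reading lies 0.4 points above Monday's, against a scatter of 0.3 points. That does not exclude a dying catalyst, but it gives us no reason to drop the balance.

The second objection is that theta and eta hold more G and may not arrive in time. Taking the gap of E above Monday's last reading, it decays at 0.0435 min⁻¹ in Monday's run and 0.0357 min⁻¹ in Tuesday's. So this rate is lower in the run with more G, but it falls by less than cG rises. We take the harsher order, minus one in cG, from Tuesday's rate. That gives 0.0267 min⁻¹ for theta and 0.0223 min⁻¹ for eta. Over 2.5 h, E then ends near 57.3% in theta and 58.0% in eta, so E leads in both.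

The forecast stands a little lower than our reckoning: “E still leads in both runs”, at 56.9% for theta (55.8% to 59.5%) and 57.3% for eta (55.8% to 61.5%).

The flasks give E first, with 56.4% in theta and 56.9% in eta.

    D ⇌ L + Q (K = 0.0860 M, k = 100 h⁻¹)
    L + G ⇌ X (K = 110 M⁻¹, k = 550 M⁻¹ h⁻¹)
    E + L ⇌ D (K = 9.10 M⁻¹, k = 1000 M⁻¹ h⁻¹)
    L → J (k = 0.210 h⁻¹)

Leaving out the passing of L into J makes no difference to E at the end of theta. The share of E in E and Q at the end of theta is 56.8%, beside our 56.7%. Theta left until 10 h holds E at 55.9%, a share of 56.1%.

Readings and results stem from a simulated flask for substances that don't exist; the scatter is artificial.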